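# Proposed total synthesis of CNP0322111.0 (cupressuflavone 4'-O-methyl ether)

## Structural features

The target is an 8,8''-linked biflavone: an acacetin unit (unprimed locants, 4'-OMe) and an apigenin unit (double-primed locants, 4'''-OH), each a 5,7-dihydroxy-2-aryl-4H-chromen-4-one, joined by one bond between C8 and C8''. There is no stereogenic carbon. The C8–C8'' axis is flanked by four oxygen-bearing carbons (C7, C8a, C7'', C8a''), so rotation is hindered, but no axial configuration is specified. The two halves differ only in one para oxygen, so the single methyl ether must survive while five other oxygens are unveiled; this rules out a global demethylation and points to hydrogenolysable ethers. Fragile points are the C2=C3 bonds of both pyranones (reducible), 5-O-benzyl ethers peri to a C4 carbonyl (labile to Lewis acids), and the ability of a free 5-hydroxyflavone to open and reclose to the 6-aryl isomer in hot strong acid. The real difficulty is twofold: the biaryl bond carries four ortho oxygens, and each pyranone must be fused to its phloroglucinol ring through the oxygen next to the axis (8-linkage, not 6-linkage). The key step exploits that, in ring A of the apigenin half, C8a'' (bearing O1'') and C4a'' (bearing the C4'' carbonyl) are neighbours, with the axis carbon C8'' on one side and the oxygenated C5'' on the other. This is the pattern left when an oxygen and an acyl group add across a 3-alkoxyaryne.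

## Logic of the disconnections

28 is traced to 27 by cutting the four benzyl–oxygen bonds. Benzyl ethers are the only ethers that can be removed without touching the methyl ether. The forward step must be a neutral hydrogenolysis that spares the two enone double bonds.

27 is opened at O1–C2 of the acacetin pyranone to give 26. The cut turns a heterocycle into an open 1,3-diketone. The forward cyclodehydration must use the hydroxyl next to the axis, and this is secured because the other ortho oxygen of 26 is still benzylated.

26 is cut between the methyl carbon of the aryl ketone and the aroyl carbon, giving 23 and 24. This removes the whole anisoyl unit in one stroke. The forward step must aroylate carbon, not the two free phenols, which calls for the fully deprotonated polyanion.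

23 is cut at the bond between the ring carbon (future C4a) and the acetyl carbon (future C4), giving 21. The two open positions of 21 are equivalent by symmetry, so no regiochemical question arises. The forward acylation must spare the benzyl ethers and the other flavone ring.

21 is traced to 20 by cutting the two acetal C–O bonds. The forward step is a mild acid methanolysis that leaves every benzyl ether in place.

20 is cut at O1''–C8a'', C4a''–C4'' and O1''–C2'', giving 14 and 17. One heterocycle and three bonds are removed, and the biaryl is reduced to a benzene-level aryne precursor. The forward step must deliver oxygen to the aryne carbon next to the axis and must close the ring in the 6-endo mode.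

17 is cut at the bond between the alkyne and the carboxyl carbon, giving 15 and carbon dioxide. The forward step is a simple acetylide carboxylation.

14 is traced through 13 to 12 by cutting the O–S bond and then the O–carbamoyl bond. The carbamate is the group that allowed both ortho positions to be metalated. The forward steps must remove it from a shielded oxygen without losing the acid-sensitive aryl–silicon bond.

12 is cut at the biaryl bond (future C8–C8''), giving 4 and 9. Both pieces are single benzene rings, and the bond is made before either heterocycle exists. The forward coupling must form a biaryl with four ortho substituents.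

4 is traced through 2 to 1 by cutting the C–Si bond and the O–carbamoyl bond. The forward metalation must occur next to the carbamate and not at a benzylic position.

9 is traced through 7 and 6 to 5 by cutting the C–I bond, the O–benzyl bond and two O–acetal bonds. The two acetal groups direct the iodine between them. The forward sequence must put two identical groups on a triol, which is only statistically selective.

## Other disconnections considered

Alternative 1: The cut is the C8–C8'' bond itself, made last between two finished flavones.
- Forward step: the two 8-iodoflavones are tied through O7 and O7'' as the methylene acetal A1. Pd(PPh3)4 and Me3SnSnMe3 would stannylate one C–I bond and close the seven-membered dibenzodioxepine A2 by intramolecular Stille coupling.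
- In favour: each 8-iodoflavone derives from a 3-iodo-2-hydroxyacetophenone by standard chemistry. Iodine fixes the linkage positions, so the 8- versus 6-question never arises. The tether turns a tetra-ortho-substituted coupling into a ring closure.
- Against: a mixed acetal of two different phenols must be assembled stepwise to avoid homodimers, and each 7-hydroxyl must be singled out. The tin reagent is toxic. Opening the diaryl methylene acetal of A2 needs a strong boron Lewis acid, which endangers the methyl ether and exposes free 5-hydroxyflavones to acid.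
- Comparison: on convergence and on placing the hard bond after both heterocycles exist, Alternative 1 is the equal or the better of the chosen plan, and its longest linear sequence should be shorter. The chosen plan makes the same bond early on plain benzene rings, where the four ortho groups are small oxygens and no seven-membered transition state is needed, and its end game is a neutral hydrogenolysis. Total step counts should be similar.

Alternative 2: The cuts run through ring A of the apigenin half (C8a''–C8'', C6''–C7'', C4a''–C8a'').
- Forward step: the cyclobutenone A3 and the aryl siloxyalkyne A4 are heated. Electrocyclic opening to a vinylketene, [2+2] addition to the electron-rich alkyne, a second ring opening and 6π closure would give the biaryl phenol A5.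
- In favour: the axis bond is never made by cross-coupling, since it starts as an aryl–alkyne bond. Ketene polarity sets the regiochemistry. A5 emerges with three differentiated oxygens and its free hydroxyl exactly at C8a''.
- Against: A4, a siloxyalkyne on a 2,6-dioxygenated aryl ring, needs ynolate chemistry and is hindered at the carbon that must bond to the ketene, and A3 is a sensitive reagent. After A5, ring C of the apigenin half must still be built by C-acylation at C4a'' in competition with the open C6'' position between two oxygens. This is the selectivity that the aryne step settles by delivering oxygen and acyl together.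
- Comparison: Alternative 2 is the better plan on avoiding a hindered palladium coupling and two metalations beside benzyl ethers. It is the equal of the chosen plan for the acacetin half, which would be built the same way. It should be longer by the three or four steps needed for ring C, and its building blocks are less accessible.

Alternative 3: The cut is C4a''–C5'' in ring A of the apigenin half.
- Forward step: the pyranone-bearing β-keto ester A6 is treated with LiN(SiMe3)2. The extended enolate of the 6-alkylpyranone would attack the ester carbon through pyranone C5, and the new ring would aromatize to A7.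
- In favour: the folding mimics polyketide biosynthesis. Ring A appears with free 5''- and 7''-hydroxyls, so A7 is one hydrogenolysis from the target. That is the shortest end game of all the plans and on this point it is better than the chosen plan. No biaryl coupling is needed, because the axis is an sp3–sp2 bond until aromatization.
- Against: A6 carries a crowded methine bound to C8 of a complete acacetin, to a pyranone and to an acetoacetate chain, and its assembly is a linear sequence on an advanced intermediate. It has several acidic sites, so O-acylation, pyranone ring opening and retro-Claisen cleavage would compete with the desired closure.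
- Comparison: mechanistically this is a Claisen-type closure against an aryne insertion, and both are reasonable. Alternative 3 is the better plan after the key step. The chosen plan is the better one before it, because 14 and 17 come from robust aromatic chemistry. Overall length should be similar or greater for Alternative 3.

Key step: step 10

## Remarks on the chemistry

- Assumption: the target is taken without a defined configuration at the C8–C8'' axis, so the route delivers the racemate.
- The silyl triflate 14 and the flavone 20 agree atom for atom with an aryne between C2 and C3 of the biphenyl (oxygen at C2, acyl at C3); no structural correction is needed.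
- Design choices: 17 is used in excess as its caesium salt because 14 is the valuable partner. The two-stage ester/rearrangement sequence is replaced by direct aroylation of the polyanion (step 13), so no anisoate ester has to be removed from O7.

## Route

Step 1
Reactants: 1 3,5-bis(benzyloxy)phenol
Product: 2 3,5-bis(benzyloxy)phenyl N,N-diethylcarbamate
Conditions: Et2NCOCl, K2CO3, MeCN, 80 °C
Reagents that add atoms: N,N-diethylcarbamoyl chloride, CCN(CC)C(Cl)=O
Why: O-carbamoylation of a phenoxide; the diethylcarbamate is the strongest oxygen-based director for ortho-metalation and sits on the oxygen that later becomes the triflate.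

Step 2
Reactants: 2 3,5-bis(benzyloxy)phenyl N,N-diethylcarbamate
Product: 4 3,5-bis(benzyloxy)-2-(trimethylsilyl)phenyl N,N-diethylcarbamate, via ortho-lithiated carbamate 3 (not isolated)
Conditions: s-BuLi, TMEDA, THF, −78 °C; then Me3SiCl, −78 °C → rt
Reagents that add atoms: chlorotrimethylsilane, C[Si](C)(C)Cl
Why: Directed ortho-metalation: the two positions next to the carbamate are equivalent and are further acidified by a benzyloxy group, so they are lithiated in preference to the position between the two benzyloxy groups. At −78 °C silylation should outrun anionic Fries migration and benzylic deprotonation.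

Step 3
Reactants: 5 phloroglucinol
Product: 6 3,5-bis(methoxymethoxy)phenol
Conditions: MOMCl (2.0 equiv), iPr2NEt, DMF–CH2Cl2, 0 °C → rt
Reagents that add atoms: chloromethyl methyl ether, COCCl
Why: Statistical O-alkylation of a symmetrical triol; the bis-ether is separated by chromatography from the mono- and tris-ethers, and the mono-ether can be resubmitted. The acetal groups later direct the lithiation between them and are the only acid-labile ethers in the route.

Step 4
Reactants: 6 3,5-bis(methoxymethoxy)phenol
Product: 7 1-(benzyloxy)-3,5-bis(methoxymethoxy)benzene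
Conditions: BnBr, K2CO3, DMF, rt
Reagents that add atoms: benzyl bromide, BrCc1ccccc1
Why: Williamson etherification of the single free phenol; this benzyl group later blocks the wrong ortho oxygen when the second pyranone is closed.

Step 5
Reactants: 7 1-(benzyloxy)-3,5-bis(methoxymethoxy)benzene
Product: 9 5-(benzyloxy)-2-iodo-1,3-bis(methoxymethoxy)benzene, via aryllithium 8 (not isolated)
Conditions: n-BuLi, THF, 0 °C; then I2, −78 °C → rt
Reagents that add atoms: iodine, [I][I]
Why: Directed ortho-metalation at the carbon between the two acetal groups, which chelate lithium from both sides; iodinolysis of the aryllithium gives the iodide at the future axis carbon only.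

Step 6
Reactants: 4 3,5-bis(benzyloxy)-2-(trimethylsilyl)phenyl N,N-diethylcarbamate; 9 5-(benzyloxy)-2-iodo-1,3-bis(methoxymethoxy)benzene
Product: 12 4,4',6-tris(benzyloxy)-2',6'-bis(methoxymethoxy)-3-(trimethylsilyl)biphenyl-2-yl N,N-diethylcarbamate, via aryllithium 10 (not isolated), via arylzinc chloride 11 (not isolated)
Conditions: 4, s-BuLi, TMEDA, THF, −78 °C; ZnCl2, −78 °C → rt; then 9, Pd2(dba)3 (2.5 mol %), RuPhos (10 mol %), THF–NMP, 70 °C
Reagents that add atoms: none
Why: A second directed ortho-metalation at the only remaining position next to the carbamate, transmetalation to zinc (which stops Fries migration and tolerates heating), then Negishi coupling. A bulky dialkylbiarylphosphine on zerovalent palladium is the catalyst type developed for biaryls with three or four ortho substituents, and here all four are small oxygen atoms.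

Step 7
Reactants: 12 4,4',6-tris(benzyloxy)-2',6'-bis(methoxymethoxy)-3-(trimethylsilyl)biphenyl-2-yl N,N-diethylcarbamate
Product: 13 4,4',6-tris(benzyloxy)-2',6'-bis(methoxymethoxy)-3-(trimethylsilyl)biphenyl-2-ol
Conditions: LiAlH4, THF, 0 °C → reflux; aq. KNaC4H4O6 work-up
Reagents that add atoms: none
Why: Hydride reduction of the aryl carbamate: addition to the carbonyl expels the aryloxide and the carbamoyl carbon leaves as an amine. Benzyl ethers, acetals and the aryl–silicon bond are inert to hydride, and the neutral work-up avoids ipso-protodesilylation of the electron-rich aryl silane.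

Step 8
Reactants: 13 4,4',6-tris(benzyloxy)-2',6'-bis(methoxymethoxy)-3-(trimethylsilyl)biphenyl-2-ol
Product: 14 4,4',6-tris(benzyloxy)-2',6'-bis(methoxymethoxy)-3-(trimethylsilyl)biphenyl-2-yl trifluoromethanesulfonate
Conditions: Tf2O, pyridine, CH2Cl2, −20 → 0 °C
Reagents that add atoms: trifluoromethanesulfonic anhydride, O=S(=O)(OS(=O)(=O)C(F)(F)F)C(F)(F)F
Why: O-sulfonylation of an ortho-silylphenol, the standard last step to fluoride-triggered aryne precursors; excess pyridine buffers the acid so that the acetals and the aryl silane survive.

Step 9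
Reactants: 15 1-(benzyloxy)-4-ethynylbenzene
Product: 17 3-[4-(benzyloxy)phenyl]prop-2-ynoic acid, via lithium acetylide 16 (not isolated)
Conditions: n-BuLi, THF, −78 °C; CO2; then aq. HCl, 0 °C
Reagents that add atoms: carbon dioxide, O=C=O
Why: Carboxylation of a lithium acetylide; the acid is isolated cold to avoid decarboxylation.

Step 10
Reactants: 14 4,4',6-tris(benzyloxy)-2',6'-bis(methoxymethoxy)-3-(trimethylsilyl)biphenyl-2-yl trifluoromethanesulfonate; 17 3-[4-(benzyloxy)phenyl]prop-2-ynoic acid
Product: 20 5,7-bis(benzyloxy)-2-[4-(benzyloxy)phenyl]-8-[4-(benzyloxy)-2,6-bis(methoxymethoxy)phenyl]-4H-chromen-4-one, via aryne 18 (not isolated), via hydroxyaryl ynone 19 (not isolated)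
Conditions: 17 (2.5 equiv), CsF (6 equiv), THF, 125 °C, sealed vessel
Reagents that add atoms: none
Why: Fluoride attacks silicon and triflate leaves, giving aryne 18 with its triple bond between C2 and C3 of the biphenyl (the future C8a'' and C4a''). The caesium carboxylate of 17 adds through oxygen to C2, and the aryl anion at C3 attacks the ester carbonyl through a four-membered transition state, shifting the acyl group from oxygen to carbon to give the ortho-acylphenoxide 19. This is the known fluoride-induced insertion of arynes into the C–O bond of carboxylic acids, which with 3-arylpropiolic acids runs on to flavones. Ring C then closes by 6-endo-dig oxa-Michael addition of the phenoxide to the ynone, and the resulting vinyl anion is protonated by bifluoride. No stereocentre is formed. The step needs oxygen to add at C2, beside the axis: the benzyloxy group at C4 distorts the aryne inductively, making C2 the more electrophilic terminus and stabilising the charge that develops at C3, as in 3-methoxybenzyne. The high temperature in THF favours the acyl shift over protonation of the aryl anion, and the excess carboxylate outcompetes attack by a neighbouring acetal oxygen, which would also need the two rings to become coplanar. Because oxygen and acyl arrive together, no choice between two ortho phenols has to be made.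

Step 11
Reactants: 20 5,7-bis(benzyloxy)-2-[4-(benzyloxy)phenyl]-8-[4-(benzyloxy)-2,6-bis(methoxymethoxy)phenyl]-4H-chromen-4-one
Product: 21 5,7-bis(benzyloxy)-2-[4-(benzyloxy)phenyl]-8-[4-(benzyloxy)-2,6-dihydroxyphenyl]-4H-chromen-4-one
Conditions: 3 M aq. HCl, MeOH–THF, 50 °C
Reagents that add atoms: none
Why: Acid-catalysed transacetalisation of the two aryl methoxymethyl ethers to methanol; dilute acid at this temperature should leave the benzyl ethers, including the peri 5''-O-benzyl group, untouched.

Step 12
Reactants: 21 5,7-bis(benzyloxy)-2-[4-(benzyloxy)phenyl]-8-[4-(benzyloxy)-2,6-dihydroxyphenyl]-4H-chromen-4-one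
Product: 23 8-[3-acetyl-4-(benzyloxy)-2,6-dihydroxyphenyl]-5,7-bis(benzyloxy)-2-[4-(benzyloxy)phenyl]-4H-chromen-4-one, via difluoroboron chelate 22 (not isolated)
Conditions: Ac2O (1.5 equiv), BF3·OEt2, EtOAc, 0 °C → rt; then NaOAc, MeOH–H2O, 60 °C
Reagents that add atoms: acetic anhydride, CC(=O)OC(C)=O
Why: BF3-mediated Friedel–Crafts (Nencki-type) acetylation of a phloroglucinol-type ring: the two open positions are equivalent, each ortho to one hydroxyl and para to the other, so only one ketone can form. The ketone is held as its difluoroboron chelate, which prevents a second acylation, and buffered methanolysis releases it along with any O-acetate. The flavone ring is deactivated by coordination of BF3 to its carbonyl.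

Step 13
Reactants: 23 8-[3-acetyl-4-(benzyloxy)-2,6-dihydroxyphenyl]-5,7-bis(benzyloxy)-2-[4-(benzyloxy)phenyl]-4H-chromen-4-one; 24 4-methoxybenzoyl chloride
Product: 26 1-{6-(benzyloxy)-3-[5,7-bis(benzyloxy)-2-(4-benzyloxyphenyl)-4-oxo-4H-chromen-8-yl]-2,4-dihydroxyphenyl}-3-(4-methoxyphenyl)propane-1,3-dione, via trilithium enolate 25 (not isolated)
Conditions: LiN(SiMe3)2 (4.5 equiv), THF, −78 → −10 °C; 24 (1.05 equiv), −78 °C → rt; then aq. HCl
Reagents that add atoms: none
Why: Direct variant of the Baker–Venkataraman acyl transfer: excess amide base forms the bis-phenoxide enolate, whose carbon is the most reactive site toward the acid chloride. Any ester formed at the ortho phenoxide would rearrange to the same diketone under the excess base, so both phenols end free and no ester hydrolysis is needed.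

Step 14
Reactants: 26 1-{6-(benzyloxy)-3-[5,7-bis(benzyloxy)-2-(4-benzyloxyphenyl)-4-oxo-4H-chromen-8-yl]-2,4-dihydroxyphenyl}-3-(4-methoxyphenyl)propane-1,3-dione
Product: 27 5-(benzyloxy)-8-{5,7-bis(benzyloxy)-2-[4-(benzyloxy)phenyl]-4-oxo-4H-chromen-8-yl}-7-hydroxy-2-(4-methoxyphenyl)-4H-chromen-4-one
Conditions: H2SO4 (cat.), AcOH, 60 °C
Reagents that add atoms: none
Why: Acid-catalysed cyclodehydration of an ortho-hydroxyaryl 1,3-diketone to the flavone; only the hydroxyl beside the axis is ortho to the diketone because the other ortho oxygen is benzylated, which fixes the 8-linkage. The intact 5-O-benzyl group also blocks Wessely–Moser isomerisation.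

Step 15
Reactants: 27 5-(benzyloxy)-8-{5,7-bis(benzyloxy)-2-[4-(benzyloxy)phenyl]-4-oxo-4H-chromen-8-yl}-7-hydroxy-2-(4-methoxyphenyl)-4H-chromen-4-one
Product: 28 5,7-dihydroxy-8-[5,7-dihydroxy-2-(4-hydroxyphenyl)-4-oxo-4H-chromen-8-yl]-2-(4-methoxyphenyl)-4H-chromen-4-one
Conditions: H2 (1 atm), Pd/C (10 wt %), THF–MeOH, rt
Reagents that add atoms: none
Why: Hydrogenolysis of four aryl benzyl ethers under neutral conditions; the aryl methyl ether is inert, and at atmospheric pressure with monitoring the pyranone double bonds should be spared.

## Compound list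

1 | 3,5-bis(benzyloxy)phenol | Oc1cc(OCc2ccccc2)cc(OCc2ccccc2)c1 | starting material
2 | 3,5-bis(benzyloxy)phenyl N,N-diethylcarbamate | CCN(CC)C(=O)Oc1cc(OCc2ccccc2)cc(OCc2ccccc2)c1 | intermediate
3 | ortho-lithiated carbamate: {2,4-bis(benzyloxy)-6-[(diethylcarbamoyl)oxy]phenyl}lithium (not isolated) | CCN(CC)C(=O)Oc1cc(OCc2ccccc2)cc(OCc2ccccc2)c1[Li] | intermediate
4 | 3,5-bis(benzyloxy)-2-(trimethylsilyl)phenyl N,N-diethylcarbamate | CCN(CC)C(=O)Oc1cc(OCc2ccccc2)cc(OCc2ccccc2)c1[Si](C)(C)C | intermediate
5 | phloroglucinol (benzene-1,3,5-triol) | Oc1cc(O)cc(O)c1 | starting material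
6 | 3,5-bis(methoxymethoxy)phenol | COCOc1cc(O)cc(OCOC)c1 | intermediate
7 | 1-(benzyloxy)-3,5-bis(methoxymethoxy)benzene | COCOc1cc(OCOC)cc(OCc2ccccc2)c1 | intermediate
8 | aryllithium: [4-(benzyloxy)-2,6-bis(methoxymethoxy)phenyl]lithium (not isolated) | COCOc1cc(OCc2ccccc2)cc(OCOC)c1[Li] | intermediate
9 | 5-(benzyloxy)-2-iodo-1,3-bis(methoxymethoxy)benzene | COCOc1cc(OCc2ccccc2)cc(OCOC)c1I | intermediate
10 | aryllithium: {2,4-bis(benzyloxy)-6-[(diethylcarbamoyl)oxy]-5-(trimethylsilyl)phenyl}lithium (not isolated) | CCN(CC)C(=O)Oc1c([Li])c(OCc2ccccc2)cc(OCc2ccccc2)c1[Si](C)(C)C | intermediate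
11 | arylzinc chloride: chloro{2,4-bis(benzyloxy)-6-[(diethylcarbamoyl)oxy]-5-(trimethylsilyl)phenyl}zinc (not isolated) | CCN(CC)C(=O)Oc1c([Zn]Cl)c(OCc2ccccc2)cc(OCc2ccccc2)c1[Si](C)(C)C | intermediate
12 | 4,4',6-tris(benzyloxy)-2',6'-bis(methoxymethoxy)-3-(trimethylsilyl)biphenyl-2-yl N,N-diethylcarbamate | COCOc1cc(OCc2ccccc2)cc(OCOC)c1-c1c(OCc2ccccc2)cc(OCc2ccccc2)c([Si](C)(C)C)c1OC(=O)N(CC)CC | intermediate
13 | 4,4',6-tris(benzyloxy)-2',6'-bis(methoxymethoxy)-3-(trimethylsilyl)biphenyl-2-ol | COCOc1cc(OCc2ccccc2)cc(OCOC)c1-c1c(OCc2ccccc2)cc(OCc2ccccc2)c([Si](C)(C)C)c1O | intermediate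
14 | 4,4',6-tris(benzyloxy)-2',6'-bis(methoxymethoxy)-3-(trimethylsilyl)biphenyl-2-yl trifluoromethanesulfonate | COCOc1cc(OCc2ccccc2)cc(OCOC)c1-c1c(OCc2ccccc2)cc(OCc2ccccc2)c([Si](C)(C)C)c1OS(=O)(=O)C(F)(F)F | intermediate
15 | 1-(benzyloxy)-4-ethynylbenzene | C#Cc1ccc(OCc2ccccc2)cc1 | starting material
16 | lithium acetylide: lithium [4-(benzyloxy)phenyl]acetylide (not isolated) | [Li]C#Cc1ccc(OCc2ccccc2)cc1 | intermediate
17 | 3-[4-(benzyloxy)phenyl]prop-2-ynoic acid | OC(=O)C#Cc1ccc(OCc2ccccc2)cc1 | intermediate
18 | aryne: 4,4',6-tris(benzyloxy)-2',6'-bis(methoxymethoxy)-2,3-didehydrobiphenyl (not isolated) | COCOc1cc(OCc2ccccc2)cc(OCOC)c1C1=C(OCc2ccccc2)C=C(OCc2ccccc2)C#C1 | intermediate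
19 | hydroxyaryl ynone: 1-[4,4',6-tris(benzyloxy)-2-hydroxy-2',6'-bis(methoxymethoxy)biphenyl-3-yl]-3-[4-(benzyloxy)phenyl]prop-2-yn-1-one, present as its caesium phenoxide (not isolated) | COCOc1cc(OCc2ccccc2)cc(OCOC)c1-c1c(OCc2ccccc2)cc(OCc2ccccc2)c(C(=O)C#Cc2ccc(OCc3ccccc3)cc2)c1O | intermediate
20 | 5,7-bis(benzyloxy)-2-[4-(benzyloxy)phenyl]-8-[4-(benzyloxy)-2,6-bis(methoxymethoxy)phenyl]-4H-chromen-4-one | COCOc1cc(OCc2ccccc2)cc(OCOC)c1-c1c(OCc2ccccc2)cc(OCc2ccccc2)c2c(=O)cc(-c3ccc(OCc4ccccc4)cc3)oc12 | intermediate
21 | 5,7-bis(benzyloxy)-2-[4-(benzyloxy)phenyl]-8-[4-(benzyloxy)-2,6-dihydroxyphenyl]-4H-chromen-4-one | Oc1cc(OCc2ccccc2)cc(O)c1-c1c(OCc2ccccc2)cc(OCc2ccccc2)c2c(=O)cc(-c3ccc(OCc4ccccc4)cc3)oc12 | intermediate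
22 | difluoroboron chelate of 23, boron bridging the acetyl oxygen and the adjacent phenol oxygen (not isolated) | CC1=[O+][B-](F)(F)Oc2c(-c3c(OCc4ccccc4)cc(OCc4ccccc4)c4c(=O)cc(-c5ccc(OCc6ccccc6)cc5)oc34)c(O)cc(OCc3ccccc3)c21 | intermediate
23 | 8-[3-acetyl-4-(benzyloxy)-2,6-dihydroxyphenyl]-5,7-bis(benzyloxy)-2-[4-(benzyloxy)phenyl]-4H-chromen-4-one (racemic about the axis) | CC(=O)c1c(OCc2ccccc2)cc(O)c(-c2c(OCc3ccccc3)cc(OCc3ccccc3)c3c(=O)cc(-c4ccc(OCc5ccccc5)cc4)oc23)c1O | intermediate
24 | 4-methoxybenzoyl chloride | COc1ccc(C(=O)Cl)cc1 | starting material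
25 | trilithium enolate of 23: two phenoxides and the methyl ketone enolate (not isolated) | C=C([O-])c1c(OCc2ccccc2)cc([O-])c(-c2c(OCc3ccccc3)cc(OCc3ccccc3)c3c(=O)cc(-c4ccc(OCc5ccccc5)cc4)oc23)c1[O-].[Li+].[Li+].[Li+] | intermediate
26 | 1-{6-(benzyloxy)-3-[5,7-bis(benzyloxy)-2-(4-benzyloxyphenyl)-4-oxo-4H-chromen-8-yl]-2,4-dihydroxyphenyl}-3-(4-methoxyphenyl)propane-1,3-dione | COc1ccc(C(=O)CC(=O)c2c(OCc3ccccc3)cc(O)c(-c3c(OCc4ccccc4)cc(OCc4ccccc4)c4c(=O)cc(-c5ccc(OCc6ccccc6)cc5)oc34)c2O)cc1 | intermediate
27 | 5-(benzyloxy)-8-{5,7-bis(benzyloxy)-2-[4-(benzyloxy)phenyl]-4-oxo-4H-chromen-8-yl}-7-hydroxy-2-(4-methoxyphenyl)-4H-chromen-4-one | COc1ccc(-c2cc(=O)c3c(OCc4ccccc4)cc(O)c(-c4c(OCc5ccccc5)cc(OCc5ccccc5)c5c(=O)cc(-c6ccc(OCc7ccccc7)cc6)oc45)c3o2)cc1 | intermediate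
28 | 5,7-dihydroxy-8-[5,7-dihydroxy-2-(4-hydroxyphenyl)-4-oxo-4H-chromen-8-yl]-2-(4-methoxyphenyl)-4H-chromen-4-one (cupressuflavone 4'-O-methyl ether, racemic about the axis) | COc1ccc(-c2cc(=O)c3c(O)cc(O)c(-c4c(O)cc(O)c5c(=O)cc(-c6ccc(O)cc6)oc45)c3o2)cc1 | target

## Step count and least certain steps

Total: 15 steps. Longest linear sequence: 12 steps, from 5 to 28 through steps 3, 4, 5, 6, 7, 8, 10, 11, 12, 13, 14 and 15.

**Step 10 (key step).** Four processes could divert it:
- Reversed regiochemistry: the twisted aryl group shields the carbon beside the axis and could steer the carboxylate to the other aryne carbon.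
- Premature protonation of the aryl anion before the acyl shift, which stops at an aryl ester.
- 5-exo closure of the ynone phenoxide in place of the 6-endo mode.
- Protodesilylation of the electron-rich aryl silane by the acid before fluoride triggers elimination.

The fallback avoids the aryne and sets out from 13. ICl in CH2Cl2 at −78 °C should replace silicon by iodine at the same carbon (ipso substitution, favoured by the β-silicon effect) to give 4,4',6-tris(benzyloxy)-3-iodo-2',6'-bis(methoxymethoxy)biphenyl-2-ol F1. Carbonylative Sonogashira annulation of F1 with 15 under CO (1 atm) with PdCl2(PPh3)2 and Et2NH at 90–120 °C is known chemistry for ortho-iodophenols and would return to the route at 20. The positions of oxygen and acyl are then fixed by bonds that already exist.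

**Step 6.** Transmetalation and reductive elimination may be slow because the arylzinc carries a carbamate buttressed by silicon and the iodide has two ortho acetal ethers; protodezincation and homocoupling would then take over. The fallback changes the order of events and sets out from 2 and 9. The zinc reagent chloro{2,4-bis(benzyloxy)-6-[(diethylcarbamoyl)oxy]phenyl}zinc F2 is made from 2 as in step 6 and coupled with 9 to give the silicon-free biaryl 4,4',6-tris(benzyloxy)-2',6'-bis(methoxymethoxy)biphenyl-2-yl N,N-diethylcarbamate F3. A second ortho-metalation (s-BuLi, TMEDA, −78 °C; Me3SiCl) at the remaining position next to the carbamate returns to the route at 12.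

**Step 7.** Hydride attack at a carbamate carbonyl flanked by a silyl group and a 2,6-disubstituted aryl ring may be slow, and forcing conditions invite loss of silicon. The fallback uses a carbamate that is released by elimination, not by attack at the carbonyl, and sets out from 1:
- Isopropyl isocyanate and Et3N give 3,5-bis(benzyloxy)phenyl N-(propan-2-yl)carbamate F4.
- Temporary N-silylation in the flask (Me3SiOTf, TMEDA), n-BuLi at −78 °C and Me3SiCl give 3,5-bis(benzyloxy)-2-(trimethylsilyl)phenyl N-(propan-2-yl)carbamate F5.
- The same metalation, then ZnCl2 and the coupling of step 6 with 9, give 4,4',6-tris(benzyloxy)-2',6'-bis(methoxymethoxy)-3-(trimethylsilyl)biphenyl-2-yl N-(propan-2-yl)carbamate F6.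
- Et2NH and DBU in MeCN at 40 °C expel the phenoxide by way of the isocyanate, and PhNTf2 added to the same flask returns to the route at 14.

**Step 12.** The Lewis acid may remove the benzyl group ortho to the new ketone, which would reopen the choice between two ortho phenols in step 14. Acylation may also stop at oxygen or occur at C6'' of the flavone. The fallback replaces electrophilic acylation by halogenation and cross-coupling and sets out from 21. NIS (1 equiv, CH2Cl2, −20 °C) should give 5,7-bis(benzyloxy)-2-[4-(benzyloxy)phenyl]-8-[4-(benzyloxy)-2,6-dihydroxy-3-iodophenyl]-4H-chromen-4-one F7. Stille coupling with tributyl(1-ethoxyvinyl)stannane and Pd(PPh3)4 gives the enol ether 8-[4-(benzyloxy)-3-(1-ethoxyvinyl)-2,6-dihydroxyphenyl]-5,7-bis(benzyloxy)-2-[4-(benzyloxy)phenyl]-4H-chromen-4-one F8, and dilute aqueous HCl hydrolyses it, returning to the route at 23.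

**Step 15.** Over-reduction of the C2=C3 bonds to flavanones is possible, and the partly debenzylated biflavone may precipitate and stop the reaction. The fallback replaces hydrogenolysis by Lewis-acid cleavage with a cation scavenger: from 27, BCl3 and pentamethylbenzene in CH2Cl2 at −78 °C should cleave the four benzyl ethers and leave the unchelated methyl ether, returning to the route at 28. This fallback makes no new compound (entry F0).

## Further compounds

F1 | step 10 | 4,4',6-tris(benzyloxy)-3-iodo-2',6'-bis(methoxymethoxy)biphenyl-2-ol | COCOc1cc(OCc2ccccc2)cc(OCOC)c1-c1c(OCc2ccccc2)cc(OCc2ccccc2)c(I)c1O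
F2 | step 6 | chloro{2,4-bis(benzyloxy)-6-[(diethylcarbamoyl)oxy]phenyl}zinc | CCN(CC)C(=O)Oc1cc(OCc2ccccc2)cc(OCc2ccccc2)c1[Zn]Cl
F3 | step 6 | 4,4',6-tris(benzyloxy)-2',6'-bis(methoxymethoxy)biphenyl-2-yl N,N-diethylcarbamate | COCOc1cc(OCc2ccccc2)cc(OCOC)c1-c1c(OCc2ccccc2)cc(OCc2ccccc2)cc1OC(=O)N(CC)CC
F4 | step 7 | 3,5-bis(benzyloxy)phenyl N-(propan-2-yl)carbamate | CC(C)NC(=O)Oc1cc(OCc2ccccc2)cc(OCc2ccccc2)c1
F5 | step 7 | 3,5-bis(benzyloxy)-2-(trimethylsilyl)phenyl N-(propan-2-yl)carbamate | CC(C)NC(=O)Oc1cc(OCc2ccccc2)cc(OCc2ccccc2)c1[Si](C)(C)C
F6 | step 7 | 4,4',6-tris(benzyloxy)-2',6'-bis(methoxymethoxy)-3-(trimethylsilyl)biphenyl-2-yl N-(propan-2-yl)carbamate | COCOc1cc(OCc2ccccc2)cc(OCOC)c1-c1c(OCc2ccccc2)cc(OCc2ccccc2)c([Si](C)(C)C)c1OC(=O)NC(C)C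
F7 | step 12 | 5,7-bis(benzyloxy)-2-[4-(benzyloxy)phenyl]-8-[4-(benzyloxy)-2,6-dihydroxy-3-iodophenyl]-4H-chromen-4-one | Oc1cc(OCc2ccccc2)c(I)c(O)c1-c1c(OCc2ccccc2)cc(OCc2ccccc2)c2c(=O)cc(-c3ccc(OCc4ccccc4)cc3)oc12
F8 | step 12 | 8-[4-(benzyloxy)-3-(1-ethoxyvinyl)-2,6-dihydroxyphenyl]-5,7-bis(benzyloxy)-2-[4-(benzyloxy)phenyl]-4H-chromen-4-one | CCOC(=C)c1c(OCc2ccccc2)cc(O)c(-c2c(OCc3ccccc3)cc(OCc3ccccc3)c3c(=O)cc(-c4ccc(OCc5ccccc5)cc4)oc23)c1O
F0 | step 15 | none | none
A1 | alternative 1 | bis(8-iodoflavon-7-yloxy)methane tether: 5-(benzyloxy)-7-({5-(benzyloxy)-2-[4-(benzyloxy)phenyl]-8-iodo-4-oxo-4H-chromen-7-yl}oxymethoxy)-8-iodo-2-(4-methoxyphenyl)-4H-chromen-4-one | COc1ccc(-c2cc(=O)c3c(OCc4ccccc4)cc(OCOc4cc(OCc5ccccc5)c5c(=O)cc(-c6ccc(OCc7ccccc7)cc6)oc5c4I)c(I)c3o2)cc1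
A2 | alternative 1 | 7,7''-O-methylene-bridged 5,5'',4'''-tri-O-benzyl biflavone | COc1ccc(-c2cc(=O)c3c(OCc4ccccc4)cc4OCOc5cc(OCc6ccccc6)c6c(=O)cc(-c7ccc(OCc8ccccc8)cc7)oc6c5-c4c3o2)cc1
A3 | alternative 2 | 3-(benzyloxy)cyclobut-2-en-1-one | O=C1C=C(OCc2ccccc2)C1
A4 | alternative 2 | ({[4-(benzyloxy)-2,6-bis(methoxymethoxy)phenyl]ethynyl}oxy)tri(propan-2-yl)silane | COCOc1cc(OCc2ccccc2)cc(OCOC)c1C#CO[Si](C(C)C)(C(C)C)C(C)C
A5 | alternative 2 | 4,4'-bis(benzyloxy)-2',6'-bis(methoxymethoxy)-6-(triisopropylsilyloxy)biphenyl-2-ol | Oc1cc(OCc2ccccc2)cc(O[Si](C(C)C)(C(C)C)C(C)C)c1-c1c(OCOC)cc(OCc2ccccc2)cc1OCOC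
A6 | alternative 3 | methyl 4-[5,7-bis(benzyloxy)-2-(4-methoxyphenyl)-4-oxo-4H-chromen-8-yl]-4-{6-[4-(benzyloxy)phenyl]-4-oxo-4H-pyran-2-yl}-3-oxobutanoate (racemic) | COc1ccc(-c2cc(=O)c3c(OCc4ccccc4)cc(OCc4ccccc4)c(C(C(=O)CC(=O)OC)c4cc(=O)cc(-c5ccc(OCc6ccccc6)cc5)o4)c3o2)cc1
A7 | alternative 3 | 5,7,4'''-tri-O-benzyl ether of the target with free 5''- and 7''-hydroxyls | COc1ccc(-c2cc(=O)c3c(OCc4ccccc4)cc(OCc4ccccc4)c(-c4c(O)cc(O)c5c(=O)cc(-c6ccc(OCc7ccccc7)cc6)oc45)c3o2)cc1
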